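**Retrosynthetic overview**

1. Target 23 comes from its tris-silyl ether 22 by one global desilylation.
2. Key disconnection (step 12): N1 is taken out of the piperidine and C2 is joined to C6. The ring N1–C2–C3–C4–C5–C6 is closed last by a Beckmann ring expansion of cyclopentanone oxime mesylate 19, in which C2 migrates from C6 to N1. In the same flask the C6–C1' bond to the whole side chain (Grignard reagent from bromide 13) is formed and hydride sets C6.
3. Enabling feature: N1 lies between C2 (CH3, H) and C6 (chain, H), so C6 can be the carbonyl carbon of a five-membered carbocycle whose C2 and C3 already carry the trans methyl and oxygen groups. The piperidine is 2,3-trans/2,6-cis (all three substituents equatorial), so axial hydride delivery to the C6=N1 imine gives the required C6 configuration.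
4. Ring fragment 19: from 2-methylcyclopent-2-en-1-one by asymmetric β-borylation/oxidation (sets C3; C2 settles trans), silylation, oximation and mesylation.
5. Chain fragment 13: from 11-bromoundec-1-ene and (S)-propylene oxide (C15'), then ozonolysis, Brown allylboration (C4'), silylation, hydroboration and bromination. The piperidine is the only ring and is formed in the key step.

Key step: step 12

Remark on the chemistry: in step 8 the ligand antipode is defined as the one that delivers boron to the C3 face giving the 3S boronate.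

Abbreviations: TBS = tert-butyldimethylsilyl; Ipc = isopinocampheyl; pin = pinacolato.

**Route**

Step 1
Reactants: 1 11-bromoundec-1-ene; 2 (S)-propylene oxide
Product: 4 (2S)-tetradec-13-en-2-ol, via undec-10-enylmagnesium bromide 3 (not isolated)
Conditions: Mg, THF, rt; then CuI (cat.), 2, THF, −30 → 0 °C; aq. NH4Cl
Reagents that add atoms: none
Why: Copper-catalysed Grignard opening of a terminal epoxide at its CH2 carbon (SN2) leaves the stereocentre of 2 untouched and so gives the 2S carbinol (C15' of the target).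

Step 2
Reactants: 4 (2S)-tetradec-13-en-2-ol
Product: 5 tert-butyldimethyl{[(2S)-tetradec-13-en-2-yl]oxy}silane
Conditions: TBSCl, imidazole, DMF, rt
Reagents that add atoms: tert-butyldimethylsilyl chloride, CC(C)(C)[Si](C)(C)Cl
Why: Imidazole-promoted silylation of an unhindered secondary alcohol gives an ether that survives ozone, organometallic reagents and hydride.

Step 3
Reactants: 5 tert-butyldimethyl{[(2S)-tetradec-13-en-2-yl]oxy}silane
Product: 7 (12S)-12-(TBSO)tridecanal, via secondary ozonide 6 (not isolated)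
Conditions: O3, CH2Cl2, −78 °C; then Me2S, −78 °C → rt
Reagents that add atoms: ozone, [O-][O+]=O
Why: Ozonolysis with reductive work-up cleaves the terminal alkene to the aldehyde with loss of one carbon; the silyl ether is inert.

Step 4
Reactants: 7 (12S)-12-(TBSO)tridecanal
Product: 9 (4S,15S)-15-(TBSO)hexadec-1-en-4-ol, via borinate ester 8 (not isolated)
Conditions: (+)-Ipc2BOMe [from (−)-α-pinene], CH2=CHCH2MgBr, Et2O, 0 °C → rt; then 7, −78 °C; then NaOH, H2O2, rt
Reagents that add atoms: allylmagnesium bromide, C=CC[Mg]Br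
Why: Brown allylboration through a chair-like six-membered transition state; the isopinocampheyl groups derived from (−)-α-pinene direct allyl transfer to the Re face of the unbranched aldehyde, which sets the new carbinol as 4S under reagent control.

Step 5
Reactants: 9 (4S,15S)-15-(TBSO)hexadec-1-en-4-ol
Product: 10 (4S,15S)-4,15-bis(TBSO)hexadec-1-ene
Conditions: TBSCl, imidazole, DMF, 40 °C
Reagents that add atoms: tert-butyldimethylsilyl chloride, CC(C)(C)[Si](C)(C)Cl
Why: Silylation of the homoallylic alcohol so that a Grignard reagent can later be made from this chain.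

Step 6
Reactants: 10 (4S,15S)-4,15-bis(TBSO)hexadec-1-ene
Product: 12 (4S,15S)-4,15-bis(TBSO)hexadecan-1-ol, via B-alkyl-9-BBN adduct 11 (not isolated)
Conditions: 9-BBN, THF, 0 °C → rt; then NaOH, H2O2, 0 °C → rt
Reagents that add atoms: hydrogen peroxide, OO
Why: Anti-Markovnikov hydroboration of the terminal alkene followed by stereoretentive oxidation gives the primary alcohol; no stereocentre is touched.

Step 7
Reactants: 12 (4S,15S)-4,15-bis(TBSO)hexadecan-1-ol
Product: 13 (4S,15S)-1-bromo-4,15-bis(TBSO)hexadecane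
Conditions: CBr4, PPh3, CH2Cl2, 0 °C
Reagents that add atoms: carbon tetrabromide, BrC(Br)(Br)Br
Why: Appel bromination of a primary alcohol under near-neutral conditions that leave the secondary silyl ethers intact.

Step 8
Reactants: 14 2-methylcyclopent-2-en-1-one
Product: 16 (2R,3S)-3-hydroxy-2-methylcyclopentan-1-one, via boronate 15 (not isolated)
Conditions: B2pin2, CuCl (cat.), NaOtBu (cat.), the appropriate enantiomer of 1-[2-(diphenylphosphino)ferrocenyl]ethyldicyclohexylphosphine (Josiphos, cat.), MeOH, THF, rt; then NaBO3·4H2O, THF/H2O, rt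
Reagents that add atoms: sodium perborate, [Na+].[O-]OB=O
Why: Copper-catalysed asymmetric conjugate borylation of a cyclic enone followed by stereoretentive C–B oxidation; the chiral bisphosphine copper–boryl complex selects the enone face and sets C3, while C2, being α to the ketone, should equilibrate to the more stable trans isomer.

Step 9
Reactants: 16 (2R,3S)-3-hydroxy-2-methylcyclopentan-1-one
Product: 17 (2R,3S)-3-(TBSO)-2-methylcyclopentan-1-one
Conditions: TBSCl, imidazole, DMF, rt
Reagents that add atoms: tert-butyldimethylsilyl chloride, CC(C)(C)[Si](C)(C)Cl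
Why: Silylation under weakly basic conditions protects the β-hydroxyl without β-elimination; any cis isomer is removed by chromatography here.

Step 10
Reactants: 17 (2R,3S)-3-(TBSO)-2-methylcyclopentan-1-one
Product: 18 (1E,2S,3S)-3-(TBSO)-2-methylcyclopentan-1-one oxime (same spatial arrangement as 17; only the CIP label at C2 changes)
Conditions: NH2OH·HCl, NaOAc, MeOH, rt
Reagents that add atoms: hydroxylamine hydrochloride, NO.Cl
Why: Oxime condensation in a buffered medium; the hydroxyl group should settle anti to the more substituted α-carbon C2 (E isomer) to avoid the 2-methyl group, and any Z isomer is separated at this stage.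

Step 11
Reactants: 18 (1E,2S,3S)-3-(TBSO)-2-methylcyclopentan-1-one oxime
Product: 19 (1E,2S,3S)-3-(TBSO)-2-methylcyclopentan-1-one O-methanesulfonyl oxime
Conditions: MsCl, Et3N, CH2Cl2, −20 °C
Reagents that add atoms: methanesulfonyl chloride, CS(=O)(=O)Cl
Why: O-Sulfonylation of the oxime at low temperature keeps the E geometry and gives the leaving group for the rearrangement; the product is used without delay.

Step 12
Reactants: 13 (4S,15S)-1-bromo-4,15-bis(TBSO)hexadecane; 19 (1E,2S,3S)-3-(TBSO)-2-methylcyclopentan-1-one O-methanesulfonyl oxime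
Product: 22 (2R,3S,6S)-6-[(4S,15S)-4,15-bis(TBSO)hexadecyl]-3-(TBSO)-2-methylpiperidine, via alkylmagnesium bromide 20 (not isolated), via tetrahydropyridine 21 (not isolated)
Conditions: 13, Mg, Et2O, rt; then 19, toluene, −78 → 0 °C; then i-Bu2AlH, toluene, −78 → 0 °C; aq. potassium sodium tartrate
Reagents that add atoms: none
Why: The magnesium centre activates the sulfonate of 19, the C1–C2 bond anti to the N–O bond migrates to nitrogen as mesylate leaves (Beckmann rearrangement, retention at the migrating C2), and the ring-expanded imidoyl cation is captured in the ion pair by the alkyl group of 20 to give the cyclic imine 21, which i-Bu2AlH then reduces. The closest known reaction type is the organoaluminium- or Grignard-mediated Beckmann rearrangement–alkylation of cycloalkanone oxime sulfonates followed by hydride reduction, an established entry to 2-alkyl- and cis-2,6-dialkylpiperidines from cyclopentanones. The piperidine ring is closed by ring expansion, a 1,2-shift of C2 from the carbonyl carbon to nitrogen that inserts N1 between C2 and C6 of the carbocycle, while the C6–C1' bond is formed in the same event. C2 and C3 are inherited unchanged from 19, and C6 is set by axial hydride delivery to the half-chair of 21 in which the trans 2-methyl and 3-silyloxy groups are both equatorial, so that the chain ends up equatorial and cis to the methyl group. The step needs migration of C2 and not of C5, which the E geometry of 19 (leaving group anti to the more substituted α-carbon) secures, and it needs ionisation to outrun α-deprotonation or attack at sulfur, which the non-polar solvent and the low temperature favour.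

Step 13
Reactants: 22 (2R,3S,6S)-6-[(4S,15S)-4,15-bis(TBSO)hexadecyl]-3-(TBSO)-2-methylpiperidine
Product: 23 (2R,3S,6S)-6-[(4S,15S)-4,15-dihydroxyhexadecyl]-2-methylpiperidin-3-ol (target)
Conditions: HCl, MeOH, 40 °C; then aq. NaOH
Reagents that add atoms: none
Why: Acid-mediated methanolysis removes the three silyl ethers in one operation, and basification frees the amine; no stereocentre is touched.

**Compound list**

1 | 11-bromoundec-1-ene | C=CCCCCCCCCCBr | starting material
2 | (S)-propylene oxide | C[C@H]1CO1 | starting material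
3 | undec-10-enylmagnesium bromide | C=CCCCCCCCCC[Mg]Br | intermediate
4 | (2S)-tetradec-13-en-2-ol | C[C@H](O)CCCCCCCCCCC=C | intermediate
5 | tert-butyldimethyl{[(2S)-tetradec-13-en-2-yl]oxy}silane | C[C@H](O[Si](C)(C)C(C)(C)C)CCCCCCCCCCC=C | intermediate
6 | 3-[(11S)-11-(TBSO)dodecyl]-1,2,4-trioxolane (secondary ozonide, both epimers at the ring carbon) | C[C@H](O[Si](C)(C)C(C)(C)C)CCCCCCCCCCC1OCOO1 | intermediate
7 | (12S)-12-(TBSO)tridecanal | C[C@H](O[Si](C)(C)C(C)(C)C)CCCCCCCCCCC=O | intermediate
8 | (4S,15S)-15-(TBSO)hexadec-1-en-4-yl diisopinocampheylborinate | C[C@H](O[Si](C)(C)C(C)(C)C)CCCCCCCCCC[C@H](OB([C@H]1C[C@H]2C[C@@H]([C@@H]1C)C2(C)C)[C@H]1C[C@H]2C[C@@H]([C@@H]1C)C2(C)C)CC=C | intermediate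
9 | (4S,15S)-15-(TBSO)hexadec-1-en-4-ol | C[C@H](O[Si](C)(C)C(C)(C)C)CCCCCCCCCC[C@H](O)CC=C | intermediate
10 | (4S,15S)-4,15-bis(TBSO)hexadec-1-ene | C[C@H](O[Si](C)(C)C(C)(C)C)CCCCCCCCCC[C@H](O[Si](C)(C)C(C)(C)C)CC=C | intermediate
11 | 9-[(4R,15S)-4,15-bis(TBSO)hexadecyl]-9-borabicyclo[3.3.1]nonane (same geometry as 10; the C4 label changes because boron ranks below carbon) | C[C@H](O[Si](C)(C)C(C)(C)C)CCCCCCCCCC[C@H](O[Si](C)(C)C(C)(C)C)CCCB1C2CCCC1CCC2 | intermediate
12 | (4S,15S)-4,15-bis(TBSO)hexadecan-1-ol | C[C@H](O[Si](C)(C)C(C)(C)C)CCCCCCCCCC[C@H](O[Si](C)(C)C(C)(C)C)CCCO | intermediate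
13 | (4S,15S)-1-bromo-4,15-bis(TBSO)hexadecane | C[C@H](O[Si](C)(C)C(C)(C)C)CCCCCCCCCC[C@H](O[Si](C)(C)C(C)(C)C)CCCBr | intermediate
14 | 2-methylcyclopent-2-en-1-one | CC1=CCCC1=O | starting material
15 | (2R,3S)-2-methyl-3-(4,4,5,5-tetramethyl-1,3,2-dioxaborolan-2-yl)cyclopentan-1-one | C[C@H]1C(=O)CC[C@@H]1B1OC(C)(C)C(C)(C)O1 | intermediate
16 | (2R,3S)-3-hydroxy-2-methylcyclopentan-1-one (methyl and hydroxyl trans) | C[C@H]1C(=O)CC[C@@H]1O | intermediate
17 | (2R,3S)-3-(TBSO)-2-methylcyclopentan-1-one | C[C@H]1C(=O)CC[C@@H]1O[Si](C)(C)C(C)(C)C | intermediate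
18 | (1E,2S,3S)-3-(TBSO)-2-methylcyclopentan-1-one oxime (OH anti to C2) | C[C@H]1/C(=N/O)CC[C@@H]1O[Si](C)(C)C(C)(C)C | intermediate
19 | (1E,2S,3S)-3-(TBSO)-2-methylcyclopentan-1-one O-methanesulfonyl oxime | C[C@H]1/C(=N/OS(C)(=O)=O)CC[C@@H]1O[Si](C)(C)C(C)(C)C | intermediate
20 | [(4S,15S)-4,15-bis(TBSO)hexadecyl]magnesium bromide | C[C@H](O[Si](C)(C)C(C)(C)C)CCCCCCCCCC[C@H](O[Si](C)(C)C(C)(C)C)CCC[Mg]Br | intermediate
21 | (2R,3S)-6-[(4S,15S)-4,15-bis(TBSO)hexadecyl]-3-(TBSO)-2-methyl-2,3,4,5-tetrahydropyridine | C[C@H](O[Si](C)(C)C(C)(C)C)CCCCCCCCCC[C@H](O[Si](C)(C)C(C)(C)C)CCCC1=N[C@H](C)[C@@H](O[Si](C)(C)C(C)(C)C)CC1 | intermediate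
22 | (2R,3S,6S)-6-[(4S,15S)-4,15-bis(TBSO)hexadecyl]-3-(TBSO)-2-methylpiperidine | C[C@H](O[Si](C)(C)C(C)(C)C)CCCCCCCCCC[C@H](O[Si](C)(C)C(C)(C)C)CCC[C@H]1CC[C@H](O[Si](C)(C)C(C)(C)C)[C@@H](C)N1 | intermediate
23 | (2R,3S,6S)-6-[(4S,15S)-4,15-dihydroxyhexadecyl]-2-methylpiperidin-3-ol | C[C@H](O)CCCCCCCCCC[C@H](O)CCC[C@H]1CC[C@H](O)[C@@H](C)N1 | target

**Step count**

Total steps: 13. Longest linear sequence: 9 (steps 1–7, 12, 13); the ring fragment is made in steps 8–11.

**Steps most likely to fail**

1. Step 12. The Grignard reagent may deprotonate C5 of 19 (azirine formation) or attack the sulfonyl sulfur instead of triggering the rearrangement, and any sulfonate that has isomerised to the Z form would send C5 instead of C2 to nitrogen. Fallback, setting out from 19 and coming back at 23: solvolysis of 19 (NaHCO3, aqueous dioxane, 60 °C) should give, by Beckmann rearrangement with capture by water, the lactam (5S,6R)-5-(TBSO)-6-methylpiperidin-2-one F1. Boc2O, DMAP and Et3N in CH2Cl2 would convert it into the N-Boc lactam F2. The Grignard reagent 20 (from 13, Mg, THF) at −78 °C should open the activated lactam to the N-Boc amino ketone F3. HCl in MeOH would remove the carbamate and the three silyl ethers, and the freed amino ketone should close to the cyclic imine F4 (not isolated). NaBH4 added at −78 → 0 °C should reduce F4 from the axial direction to 23.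

2. Step 8. The copper–boryl catalyst may discriminate poorly between the faces of an α-substituted enone, and the β-hydroxy ketone may dehydrate while C2 equilibrates. Fallback, setting out from 14 and coming back at 17: Corey–Bakshi–Shibata reduction with (R)-2-methyl-CBS-oxazaborolidine (cat.) and BH3·SMe2 in THF at −40 °C should give (1S)-2-methylcyclopent-2-en-1-ol F5. BzCl in pyridine gives the benzoate F6. Hydroboration (BH3·THF, 0 °C) then NaBO3·4H2O, anti to the benzoate and syn across the alkene, should give the alcohol F7 with the methyl and hydroxyl groups trans. TBSCl and imidazole give the silyl ether F8, K2CO3 in MeOH the alcohol F9, and Dess–Martin periodinane oxidises F9 to 17.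

3. Step 4. Incomplete facial selectivity in the allyl transfer would give the C4 epimer, which cannot be separated later because the stereocentres are remote. Fallback, setting out from 5 and coming back at 9: mCPBA in CH2Cl2 epoxidises 5 to the epoxide F10 as a mixture of oxirane epimers. Hydrolytic kinetic resolution with (S,S)-(salen)Co(OAc) (the antipode that spares the S oxirane) and about half an equivalent of water should leave the (S)-oxirane F11 and hydrolyse the other epimer to the diol. CuI-catalysed opening of F11 at its terminal carbon with vinylmagnesium bromide in THF at −30 °C gives 9.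

Further compounds
F1 | step 12 | (5S,6R)-5-(TBSO)-6-methylpiperidin-2-one | C[C@H]1NC(=O)CC[C@@H]1O[Si](C)(C)C(C)(C)C
F2 | step 12 | tert-butyl (2R,3S)-3-(TBSO)-2-methyl-6-oxopiperidine-1-carboxylate | C[C@H]1N(C(=O)OC(C)(C)C)C(=O)CC[C@@H]1O[Si](C)(C)C(C)(C)C
F3 | step 12 | tert-butyl N-[(2R,3S,10S,21S)-3,10,21-tris(TBSO)-6-oxodocosan-2-yl]carbamate | C[C@@H](NC(=O)OC(C)(C)C)[C@@H](O[Si](C)(C)C(C)(C)C)CCC(=O)CCC[C@@H](O[Si](C)(C)C(C)(C)C)CCCCCCCCCC[C@H](C)O[Si](C)(C)C(C)(C)C
F4 | step 12 | (2R,3S)-6-[(4S,15S)-4,15-dihydroxyhexadecyl]-2-methyl-2,3,4,5-tetrahydropyridin-3-ol | C[C@H](O)CCCCCCCCCC[C@H](O)CCCC1=N[C@H](C)[C@@H](O)CC1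
F5 | step 8 | (1S)-2-methylcyclopent-2-en-1-ol | CC1=CCC[C@@H]1O
F6 | step 8 | (1S)-2-methylcyclopent-2-en-1-yl benzoate | CC1=CCC[C@@H]1OC(=O)c1ccccc1
F7 | step 8 | (1S,2R,3S)-3-hydroxy-2-methylcyclopentyl benzoate | C[C@H]1[C@@H](OC(=O)c2ccccc2)CC[C@@H]1O
F8 | step 8 | (1S,2S,3S)-3-(TBSO)-2-methylcyclopentyl benzoate | C[C@H]1[C@@H](OC(=O)c2ccccc2)CC[C@@H]1O[Si](C)(C)C(C)(C)C
F9 | step 8 | (1S,2S,3S)-3-(TBSO)-2-methylcyclopentan-1-ol | C[C@H]1[C@@H](O)CC[C@@H]1O[Si](C)(C)C(C)(C)C
F10 | step 4 | tert-butyldimethyl{[(2S)-12-(oxiran-2-yl)dodecan-2-yl]oxy}silane (both oxirane epimers) | C[C@H](O[Si](C)(C)C(C)(C)C)CCCCCCCCCCC1CO1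
F11 | step 4 | tert-butyldimethyl({(2S)-12-[(2S)-oxiran-2-yl]dodecan-2-yl}oxy)silane | C[C@H](O[Si](C)(C)C(C)(C)C)CCCCCCCCCC[C@H]1CO1
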